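By 21 min the north run has turned 40.8% of its substrate, and its slope has dropped from 0.0162 M min⁻¹ over the first 2.1 min to about 0.00725 M min⁻¹ over the last interval, which is lower. The question is what the same charge holds at 63 min.

the same everywhere: catalyst 0.00100 M

| flask | substrate | partner | product | time |
|---|---|---|---|---|
| north | 0.500 M | 0.600 M |  |  |
| north-west | 0.250 M | 0.350 M |  |  |
| south | 0.750 M | 0.600 M |  |  |
| west | 0.500 M | 0.600 M | 0.250 M |  |
| north-east | 0.500 M | 0.600 M |  | 63 min |

| run | time / min | [product] / M |
|---|---|---|
| north run | 0.84 | 0.016 |
| north run | 1.3 | 0.025 |
| north run | 2.1 | 0.034 |
| north run | 3.3 | 0.050 |
| north run | 5.3 | 0.078 |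
| north run | 8.4 | 0.110 |
| north run | 13 | 0.146 |
| north run | 21 | 0.204 |
| north-west run | 0.84 | 0.011 |
| north-west run | 1.3 | 0.014 |
| north-west run | 2.1 | 0.021 |
| north-west run | 3.3 | 0.032 |
| north-west run | 5.3 | 0.042 |
| north-west run | 8.4 | 0.050 |
| north-west run | 13 | 0.074 |
| north-west run | 21 | 0.102 |
| south run | 0.84 | 0.020 |
| south run | 1.3 | 0.031 |
| south run | 2.1 | 0.043 |
| south run | 3.3 | 0.065 |
| south run | 5.3 | 0.093 |
| south run | 8.4 | 0.132 |
| south run | 13 | 0.177 |
| south run | 21 | 0.240 |
| west run | 0.84 | 0.259 |
| west run | 1.3 | 0.267 |
| west run | 2.1 | 0.270 |
| west run | 3.3 | 0.283 |
| west run | 5.3 | 0.293 |
| west run | 8.4 | 0.317 |
| west run | 13 | 0.352 |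
| west run | 21 | 0.390 |

(standard deviation of a reading: 0.003 M)

1. the power of [partner] that the first rate follows, about the charge of the north run; measure it at two percent of substrate made into product
2. the power of [substrate] that the first rate follows, about the charge of the north run; measure it at two percent of substrate made into product (one fixed amount of product, the same in the runs compared)
3. the north-west run starts with 0.250 M less of substrate and of partner than the north run, and with no product. Compared where both hold the same amount of substrate, once fifteen percent of what the north-west run was charged with has turned into product, is the north-west run faster, slower or alike (within a tenth)?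
4. product in the north-east run at 63 min, as a share of the substrate charged

- Overall: substrate + partner -> product, with catalyst as catalyst.
- Constant volume, constant temperature.
- Readings of a species count what is bound in complexes too.
- An order is taken over about fifteen percent of the charge, up and down.

A rate constant ties a rate to what the flask holds, so the cleanest comparison is between two flasks that differ in one species. The north and west runs are such a pair. At equal amounts made they hold the same substrate and the same partner, but the west run carries extra product equal to half of the north charge. The north run makes 0.146 M by 13 min, whereas the west run gains 0.140 M in 21 min, so the west run is slower than the north run. This slowing is product inhibition. The ratio of the two mean rates is called here the stretch: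

stretch = 0.0112 M min⁻¹ / 0.00667 M min⁻¹ = 1.68

This stretch is the factor by which the extra product lengthens the time for the same turnover. Can it be frozen? Earlier, the west run gains 0.0670 M by 8.4 min and the north run makes 0.078 M by 5.3 min, which gives a stretch of 1.85, close enough to carry forward as a constant, though it is a reading with scatter.

The north-west run forms the same kind of pair with the north run. Its charge has 0.250 M less of both substrate and partner, so when the north run has turned half of its charge, it holds what the north-west run started with, plus that much product. From there on, at equal substrate, the north-west run should be faster than the north run by the stretch, which exceeds the margin of a tenth.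

The readings of the north run end at 0.204 M, which is 0.0460 M short of that point, and at the last slope of 0.00725 M min⁻¹ that remainder puts the crossing at about 27.3 min. The north-east run has the north charge, so its last 35.7 min correspond to a shorter north-west time:

north-west time = 35.7 min / 1.68 = 21.2 min

That is about the time of the last north-west reading, where the north-west run has made 20.4% of the north charge. Added to the 50.0% already turned, this gives my reckoning:

share at 63 min = 70.4%

The forecast differs. It gives 73% (range 65% to 80%), from “Stepping the rate law forward”, which is higher than my figure. It puts the partner order at 0.2 (0 to 0.55) and the substrate order at 0.55 (0.35 to 0.75), and it calls the north-west run faster.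

The north-east run stands at 65.9% at 63 min, lower than both figures. The partner order is 0.59, higher than the forecast's range allowed, the substrate order is 0.54, and the north-west run is faster.

    catalyst + partner ⇌ catalyst-reagent complex, settled at all times (9.470 M⁻¹)
    catalyst-reagent complex + substrate → product + catalyst (82.20 M⁻¹ min⁻¹)
    catalyst + substrate ⇌ idle catalyst-substrate complex, settled at all times (13.00 M⁻¹)
    catalyst + product ⇌ catalyst-product complex, settled at all times (42.90 M⁻¹)

Parking catalyst as the idle catalyst-substrate complex moves the readings by 11 times their scatter. Beyond the 50.0% that the north run has turned at 32.2 min, the north-east run gained 15.9% of its charge, which the north-west readings reach at about 14.6 min. The stretch over that part of the run is therefore 2.11, larger than the frozen 1.68.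

The runs were computed with constants of no real substance, noise included.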